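**Strategy.** Everything rests on disconnecting C3–C4 of the pyran ring (ring C) of the upper flavan unit. Its C4 is a doubly benzylic methine between ring A (ortho to O1, para to O7) and ring D, the benzene ring of the lower flavan-3,4-diol; it is carried as a benzhydryl 2-pyridyl sulfone assembled by a convergent aryl–aldehyde union. C3 is the carbonyl carbon of an α-aryloxy aldehyde whose C2 centre stems from (S)-4-hydroxymandelic acid. SmI2 reduction makes C4 nucleophilic; it closes ring C onto the aldehyde and sets C3 and C4 in one operation, leaving only deprotection.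

Key step: step 15

Remarks on the chemistry:
- (S)-4-Hydroxymandelic acid is assumed to be purchasable as a single enantiomer.
- Flavan numbering (O1, C2, C3, C4, C4a, C5–C8, C8a) is used for both units.
- The target has a 2,3-cis-3,4-trans upper unit (2R,3R,4S) and a 2,3-trans-3,4-trans lower unit (2R,3S,4R).
- "Ar-D" means the residue of 10 bonded through C6 in place of bromine.

**Route**

Step 1
Reactants: 1 1-(2,3,4-trihydroxyphenyl)ethanone
Product: 2 1-[3,4-bis(benzyloxy)-2-hydroxyphenyl]ethanone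
Conditions: BnBr (2.1 equiv), K2CO3, DMF, rt
Reagents that add atoms: benzyl bromide, BrCc1ccccc1
Why: Williamson etherification; the 2-OH is tied up in a hydrogen bond to the acetyl group and should stay free with two equivalents of benzyl bromide.

Step 2
Reactants: 2 1-[3,4-bis(benzyloxy)-2-hydroxyphenyl]ethanone
Product: 3 1-[3,4-bis(benzyloxy)-5-bromo-2-hydroxyphenyl]ethanone
Conditions: NBS, MeCN, 0 °C
Reagents that add atoms: N-bromosuccinimide, O=C1CCC(=O)N1Br
Why: Electrophilic aromatic bromination should go to C5, the only free position that is para to the free phenol and ortho to a benzyloxy group.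

Step 3
Reactants: 3 1-[3,4-bis(benzyloxy)-5-bromo-2-hydroxyphenyl]ethanone
Product: 4 1-[3,4-bis(benzyloxy)-5-bromo-2-(methoxymethoxy)phenyl]ethanone
Conditions: NaH, MOMCl, THF/DMF, 0 °C
Reagents that add atoms: chloromethyl methyl ether, COCCl
Why: Williamson-type acetal protection of the phenoxide, needed so that the chalcone cannot cyclise under the basic steps that follow.

Step 4
Reactants: 4 1-[3,4-bis(benzyloxy)-5-bromo-2-(methoxymethoxy)phenyl]ethanone; 5 4-(benzyloxy)benzaldehyde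
Product: 6 (E)-1-[3,4-bis(benzyloxy)-5-bromo-2-(methoxymethoxy)phenyl]-3-[4-(benzyloxy)phenyl]prop-2-en-1-one
Conditions: KOH, EtOH/THF, rt
Reagents that add atoms: none
Why: Claisen–Schmidt aldol condensation; dehydration of the aldol should give the E-enone.

Step 5
Reactants: 6 (E)-chalcone
Product: 7 [3,4-bis(benzyloxy)-5-bromo-2-(methoxymethoxy)phenyl][(2R,3S)-3-(4-benzyloxyphenyl)oxiran-2-yl]methanone
Conditions: poly-L-leucine, urea–H2O2, DBU, THF, rt
Reagents that add atoms: urea–hydrogen peroxide, OO.NC(N)=O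
Why: Juliá–Colonna epoxidation; the helical poly-L-leucine binds the hydroperoxide adduct and delivers oxygen to one enone face, which should give the (2R,3S)-trans-epoxide.

Step 6
Reactants: 7 (2R,3S)-epoxy ketone
Product: 8 (2R,3R)-7,8-bis(benzyloxy)-2-[4-(benzyloxy)phenyl]-6-bromo-3-hydroxychroman-4-one (2,3-trans)
Conditions: HCl, MeOH/THF, 55 °C
Reagents that add atoms: none
Why: Acid cleaves the MOM acetal and the freed phenol opens the epoxide at the benzylic carbon (6-endo epoxide-opening cyclisation); C3 keeps the configuration of the epoxide α-carbon and C2 is set trans to it by inversion, which is also the diequatorial arrangement.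

Step 7
Reactants: 8 (2R,3R)-dihydroflavonol
Product: 9 (2R,3S,4R)-7,8-bis(benzyloxy)-2-[4-(benzyloxy)phenyl]-6-bromochromane-3,4-diol (2,3-trans-3,4-trans)
Conditions: NaBH4, MeOH/THF, 0 °C
Reagents that add atoms: none
Why: Borohydride ketone reduction; axial hydride attack on the half-chair should give the equatorial 4-OH, trans to the equatorial 3-OH.

Step 8
Reactants: 9 (2R,3S,4R)-diol
Product: 10 3,4-bis-O-(tert-butyldimethylsilyl) ether of 9 (configuration unchanged)
Conditions: TBSOTf, 2,6-lutidine, CH2Cl2, −78 to 0 °C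
Reagents that add atoms: tert-butyldimethylsilyl triflate, CC(C)(C)[Si](C)(C)OS(=O)(=O)C(F)(F)F
Why: Silyl ether formation; the silyl ethers tolerate the aryl-metal and SmI2 steps and can be removed with fluoride before hydrogenolysis.

Step 9
Reactants: 11 2,3,4-trihydroxybenzaldehyde
Product: 12 3,4-bis(benzyloxy)-2-hydroxybenzaldehyde
Conditions: BnBr (2.1 equiv), K2CO3, DMF, rt
Reagents that add atoms: benzyl bromide, BrCc1ccccc1
Why: Williamson etherification; the 2-OH chelated to the formyl group should stay free.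

Step 10
Reactants: 13 (S)-2-hydroxy-2-(4-hydroxyphenyl)acetic acid
Product: 14 benzyl (S)-2-[4-(benzyloxy)phenyl]-2-hydroxyacetate
Conditions: BnBr (2.1 equiv), K2CO3, DMF, rt
Reagents that add atoms: benzyl bromide, BrCc1ccccc1
Why: Williamson O-alkylation of carboxylate and phenoxide; K2CO3 does not deprotonate the secondary alcohol and the stereocentre is not touched.

Step 11
Reactants: 12 3,4-bis(benzyloxy)-2-hydroxybenzaldehyde; 14 benzyl (S)-2-[4-(benzyloxy)phenyl]-2-hydroxyacetate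
Product: 15 benzyl (R)-2-[2,3-bis(benzyloxy)-6-formylphenoxy]-2-[4-(benzyloxy)phenyl]acetate
Conditions: PPh3, DIAD, THF, 0 °C to rt
Reagents that add atoms: none
Why: Mitsunobu etherification; SN2 displacement of the oxyphosphonium group by the acidic salicylaldehyde-type phenol inverts the α-carbon (S to R), and the adjacent ester suppresses ionisation, so the future C2 should be set cleanly.

Step 12
Reactants: 10 bis-silyl bromide; 15 benzyl (R)-2-[2,3-bis(benzyloxy)-6-formylphenoxy]-2-[4-(benzyloxy)phenyl]acetate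
Product: 18 benzyl (2R)-2-{2,3-bis(benzyloxy)-6-[hydroxy(Ar-D)methyl]phenoxy}-2-[4-(benzyloxy)phenyl]acetate (both carbinol epimers), via aryllithium 16 (not isolated), via aryltitanium triisopropoxide 17 (not isolated)
Conditions: n-BuLi, THF, −78 °C; ClTi(OiPr)3, −78 to −40 °C; then 15, −40 to 0 °C; aq NH4Cl
Reagents that add atoms: none
Why: Bromine–lithium exchange and transmetalation give a non-basic aryltitanium that undergoes carbonyl 1,2-addition to the aldehyde only, sparing the ester and the acidic C2–H; the new carbinol centre forms unselectively and is erased in steps 13 and 15.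

Step 13
Reactants: 18 diaryl carbinol
Product: 19 benzyl (2R)-2-{2,3-bis(benzyloxy)-6-[(Ar-D)(pyridin-2-ylsulfonyl)methyl]phenoxy}-2-[4-(benzyloxy)phenyl]acetate (both epimers at the sulfonyl carbon)
Conditions: sodium pyridine-2-sulfinate, TFA, CH2Cl2, 0 °C
Reagents that add atoms: sodium pyridine-2-sulfinate, [Na+].[O-]S(=O)c1ccccn1
Why: SN1 substitution; the benzhydryl cation, stabilised by O1 and O7 of ring A and by O7 and O1 of ring D, should form under mild acid and be captured at sulfur by the ambident sulfinate to give the thermodynamically favoured sulfone.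

Step 14
Reactants: 19 pyridyl sulfone ester
Product: 20 (2R)-2-{2,3-bis(benzyloxy)-6-[(Ar-D)(pyridin-2-ylsulfonyl)methyl]phenoxy}-2-[4-(benzyloxy)phenyl]acetaldehyde
Conditions: iBu2AlH (2.2 equiv), CH2Cl2, −78 °C; aq potassium sodium tartrate
Reagents that add atoms: none
Why: Partial ester reduction through a chelated tetrahedral aluminium hemiacetal that collapses only on work-up; the aldehyde is used at once so that the C2 centre is not lost by enolisation.

Step 15
Reactants: 20 sulfonyl aldehyde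
Product: 22 hexa-O-benzyl-3,4-bis-O-(tert-butyldimethylsilyl) dimer with free upper 3-OH (upper unit 2R,3R and 2,3-cis-3,4-trans), via benzhydrylsamarium diiodide 21 (not isolated)
Conditions: SmI2 (3 equiv), THF, −78 to 0 °C, slow addition of 20; aq NH4Cl
Reagents that add atoms: none
Why: Proposed new method: SmI2 transfers two electrons to the 2-pyridyl sulfone, whose pyridine nitrogen and sulfonyl oxygen chelate samarium, so that pyridine-2-sulfinate is lost and the benzhydryl carbanion is held on trivalent samarium (21), which then adds to the samarium-activated aldehyde carbon C3. The closest known reaction types are the SmI2 Barbier couplings of glycosyl 2-pyridyl sulfones with aldehydes and the intramolecular SmI2 Barbier cyclisations of benzylic halides onto carbonyl groups; no such closure of a bis-benzylic sulfone onto an α-aryloxy aldehyde is known. Ring C closes by a 6-exo-trig attack of C4 on C3. C3 is set by C2: in the half-chair with the C2 aryl group equatorial, trivalent samarium bridges the carbonyl oxygen and O1, which places O3 axial and cis to that aryl group; C4 is set by C3 and ring A: the ring D aryl group takes the pseudoaxial site, anti to the bulky samarium alkoxide and clear of the peri hydrogen at C5, which gives the 3,4-trans arrangement. The step needs reduction of the sulfone ahead of the aldehyde and survival of the labile C2 centre; the chelating, bis-benzylic sulfone should accept electrons far faster than an aliphatic aldehyde in THF without HMPA, and slow addition keeps the medium free of base because each carbanion is trapped intramolecularly.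

Step 16
Reactants: 22 bis-silyl hexabenzyl dimer
Product: 23 hexa-O-benzyl ether of the target (free upper 3-OH and lower 3,4-diol)
Conditions: Bu4NF, AcOH, THF, rt
Reagents that add atoms: none
Why: Fluoride-mediated desilylation, buffered with acetic acid, should free the lower 3,4-diol while all phenols are still benzylated and no stereocentre is touched.

Step 17
Reactants: 23 hexa-O-benzyl ether
Product: 24 (2R,3S,4R)-2-(4-hydroxyphenyl)-6-[(2R,3R,4S)-3,7,8-trihydroxy-2-(4-hydroxyphenyl)chroman-4-yl]chromane-3,4,7,8-tetrol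
Conditions: H2 (1 atm), Pd(OH)2/C, THF/MeOH, rt
Reagents that add atoms: none
Why: Catalytic hydrogenolysis of the six aryl benzyl ethers under neutral conditions; the benzylic 4-OH, both C2–O1 bonds and the interflavan bond are expected to survive at one atmosphere and short contact time.

**Compound list**

1 | 1-(2,3,4-trihydroxyphenyl)ethanone | CC(=O)c1ccc(O)c(O)c1O | starting material
2 | 1-[3,4-bis(benzyloxy)-2-hydroxyphenyl]ethanone | CC(=O)c1ccc(OCc2ccccc2)c(OCc2ccccc2)c1O | intermediate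
3 | 1-[3,4-bis(benzyloxy)-5-bromo-2-hydroxyphenyl]ethanone | CC(=O)c1cc(Br)c(OCc2ccccc2)c(OCc2ccccc2)c1O | intermediate
4 | 1-[3,4-bis(benzyloxy)-5-bromo-2-(methoxymethoxy)phenyl]ethanone | COCOc1c(C(C)=O)cc(Br)c(OCc2ccccc2)c1OCc1ccccc1 | intermediate
5 | 4-(benzyloxy)benzaldehyde | O=Cc1ccc(OCc2ccccc2)cc1 | starting material
6 | (E)-1-[3,4-bis(benzyloxy)-5-bromo-2-(methoxymethoxy)phenyl]-3-[4-(benzyloxy)phenyl]prop-2-en-1-one | COCOc1c(C(=O)/C=C/c2ccc(OCc3ccccc3)cc2)cc(Br)c(OCc2ccccc2)c1OCc1ccccc1 | intermediate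
7 | [3,4-bis(benzyloxy)-5-bromo-2-(methoxymethoxy)phenyl][(2R,3S)-3-(4-benzyloxyphenyl)oxiran-2-yl]methanone | COCOc1c(C(=O)[C@@H]2O[C@H]2c2ccc(OCc3ccccc3)cc2)cc(Br)c(OCc2ccccc2)c1OCc1ccccc1 | intermediate
8 | (2R,3R)-7,8-bis(benzyloxy)-2-[4-(benzyloxy)phenyl]-6-bromo-3-hydroxychroman-4-one | O=C1[C@H](O)[C@@H](c2ccc(OCc3ccccc3)cc2)Oc2c(OCc3ccccc3)c(OCc3ccccc3)c(Br)cc21 | intermediate
9 | (2R,3S,4R)-7,8-bis(benzyloxy)-2-[4-(benzyloxy)phenyl]-6-bromochromane-3,4-diol | Brc1cc2c(c(OCc3ccccc3)c1OCc1ccccc1)O[C@H](c1ccc(OCc3ccccc3)cc1)[C@@H](O)[C@@H]2O | intermediate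
10 | 3,4-bis-O-(tert-butyldimethylsilyl) ether of 9 (2,3-trans-3,4-trans, 2R) | Brc1cc2c(c(OCc3ccccc3)c1OCc1ccccc1)O[C@H](c1ccc(OCc3ccccc3)cc1)[C@@H](O[Si](C)(C)C(C)(C)C)[C@@H]2O[Si](C)(C)C(C)(C)C | intermediate
11 | 2,3,4-trihydroxybenzaldehyde | O=Cc1ccc(O)c(O)c1O | starting material
12 | 3,4-bis(benzyloxy)-2-hydroxybenzaldehyde | O=Cc1ccc(OCc2ccccc2)c(OCc2ccccc2)c1O | intermediate
13 | (S)-2-hydroxy-2-(4-hydroxyphenyl)acetic acid | O=C(O)[C@@H](O)c1ccc(O)cc1 | starting material
14 | benzyl (S)-2-[4-(benzyloxy)phenyl]-2-hydroxyacetate | O=C(OCc1ccccc1)[C@@H](O)c1ccc(OCc2ccccc2)cc1 | intermediate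
15 | benzyl (R)-2-[2,3-bis(benzyloxy)-6-formylphenoxy]-2-[4-(benzyloxy)phenyl]acetate | O=C(OCc1ccccc1)[C@H](Oc1c(C=O)ccc(OCc2ccccc2)c1OCc1ccccc1)c1ccc(OCc2ccccc2)cc1 | intermediate
16 | aryllithium from 10 (lithium at C6) | [Li]c1cc2c(c(OCc3ccccc3)c1OCc1ccccc1)O[C@H](c1ccc(OCc3ccccc3)cc1)[C@@H](O[Si](C)(C)C(C)(C)C)[C@@H]2O[Si](C)(C)C(C)(C)C | intermediate (not isolated)
17 | aryltitanium triisopropoxide from 16 | CC(C)O[Ti](OC(C)C)(OC(C)C)c1cc2c(c(OCc3ccccc3)c1OCc1ccccc1)O[C@H](c1ccc(OCc3ccccc3)cc1)[C@@H](O[Si](C)(C)C(C)(C)C)[C@@H]2O[Si](C)(C)C(C)(C)C | intermediate (not isolated)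
18 | benzyl (2R)-2-{2,3-bis(benzyloxy)-6-[hydroxy(Ar-D)methyl]phenoxy}-2-[4-(benzyloxy)phenyl]acetate, both carbinol epimers | O=C(OCc1ccccc1)[C@H](Oc1c(C(O)c2cc3c(c(OCc4ccccc4)c2OCc2ccccc2)O[C@H](c2ccc(OCc4ccccc4)cc2)[C@@H](O[Si](C)(C)C(C)(C)C)[C@@H]3O[Si](C)(C)C(C)(C)C)ccc(OCc2ccccc2)c1OCc1ccccc1)c1ccc(OCc2ccccc2)cc1 | intermediate
19 | benzyl (2R)-2-{2,3-bis(benzyloxy)-6-[(Ar-D)(pyridin-2-ylsulfonyl)methyl]phenoxy}-2-[4-(benzyloxy)phenyl]acetate, both epimers | O=C(OCc1ccccc1)[C@H](Oc1c(C(c2cc3c(c(OCc4ccccc4)c2OCc2ccccc2)O[C@H](c2ccc(OCc4ccccc4)cc2)[C@@H](O[Si](C)(C)C(C)(C)C)[C@@H]3O[Si](C)(C)C(C)(C)C)S(=O)(=O)c2ccccn2)ccc(OCc2ccccc2)c1OCc1ccccc1)c1ccc(OCc2ccccc2)cc1 | intermediate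
20 | (2R)-2-{2,3-bis(benzyloxy)-6-[(Ar-D)(pyridin-2-ylsulfonyl)methyl]phenoxy}-2-[4-(benzyloxy)phenyl]acetaldehyde | O=C[C@H](Oc1c(C(c2cc3c(c(OCc4ccccc4)c2OCc2ccccc2)O[C@H](c2ccc(OCc4ccccc4)cc2)[C@@H](O[Si](C)(C)C(C)(C)C)[C@@H]3O[Si](C)(C)C(C)(C)C)S(=O)(=O)c2ccccn2)ccc(OCc2ccccc2)c1OCc1ccccc1)c1ccc(OCc2ccccc2)cc1 | intermediate
21 | benzhydrylsamarium diiodide from 20 (samarium on the future C4) | O=C[C@H](Oc1c(C(c2cc3c(c(OCc4ccccc4)c2OCc2ccccc2)O[C@H](c2ccc(OCc4ccccc4)cc2)[C@@H](O[Si](C)(C)C(C)(C)C)[C@@H]3O[Si](C)(C)C(C)(C)C)[Sm](I)I)ccc(OCc2ccccc2)c1OCc1ccccc1)c1ccc(OCc2ccccc2)cc1 | intermediate (not isolated)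
22 | hexa-O-benzyl-3,4-bis-O-(tert-butyldimethylsilyl) dimer: upper unit (2R,3R), 2,3-cis-3,4-trans, free 3-OH, bonded through C4 to C6 of the lower unit | c1ccccc1COc1ccc([C@H]2Oc3c(ccc(OCc4ccccc4)c3OCc3ccccc3)[C@H](c3cc4c(c(OCc5ccccc5)c3OCc3ccccc3)O[C@H](c3ccc(OCc5ccccc5)cc3)[C@@H](O[Si](C)(C)C(C)(C)C)[C@@H]4O[Si](C)(C)C(C)(C)C)[C@H]2O)cc1 | intermediate
23 | hexa-O-benzyl ether of the target (all six phenols benzylated, three alcohols free) | c1ccccc1COc1ccc([C@H]2Oc3c(ccc(OCc4ccccc4)c3OCc3ccccc3)[C@H](c3cc4c(c(OCc5ccccc5)c3OCc3ccccc3)O[C@H](c3ccc(OCc5ccccc5)cc3)[C@@H](O)[C@@H]4O)[C@H]2O)cc1 | intermediate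
24 | (2R,3S,4R)-2-(4-hydroxyphenyl)-6-[(2R,3R,4S)-3,7,8-trihydroxy-2-(4-hydroxyphenyl)chroman-4-yl]chromane-3,4,7,8-tetrol | Oc1ccc([C@H]2Oc3c(ccc(O)c3O)[C@H](c3cc4c(c(O)c3O)O[C@H](c3ccc(O)cc3)[C@@H](O)[C@@H]4O)[C@H]2O)cc1 | target

**Step count and risks**

Total step count: 17. Longest linear sequence: 14 steps (steps 1–8, then 12–17).

Steps most likely to fail:

1. Step 15 (proposed new method). The closure may fail through protonation or dimerisation of the benzhydryl intermediate before it reaches the carbonyl group, through reductive loss of the aryloxy group after ketyl formation, or through closure via the wrong half-chair, giving poor control at C3 or C4. The fallback closes the same ring bond on a simple benzylic bromide with known chemistry and brings in ring D afterwards by the classical arylation trans to the 3-hydroxyl. It sets out from 15 and returns at 22.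
   - NaBH4 (MeOH/THF, 0 °C) would reduce the aryl aldehyde to benzyl (R)-2-[2,3-bis(benzyloxy)-6-(hydroxymethyl)phenoxy]-2-[4-(benzyloxy)phenyl]acetate F1.
   - PPh3/CBr4 would convert it into benzyl (R)-2-[2,3-bis(benzyloxy)-6-(bromomethyl)phenoxy]-2-[4-(benzyloxy)phenyl]acetate F2.
   - iBu2AlH at −78 °C would give (R)-2-[2,3-bis(benzyloxy)-6-(bromomethyl)phenoxy]-2-[4-(benzyloxy)phenyl]acetaldehyde F3.
   - An intramolecular Nozaki–Hiyama benzylation (CrCl2, catalytic LiI, THF) would form the C3–C4 bond and give (2R)-7,8-bis(benzyloxy)-2-[4-(benzyloxy)phenyl]chroman-3-ol F4 as C3 epimers.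
   - Dess–Martin oxidation would give (R)-7,8-bis(benzyloxy)-2-[4-(benzyloxy)phenyl]chroman-3-one F5, and LiBH(s-Bu)3 at −78 °C should converge on the 2,3-cis alcohol (2R,3R)-7,8-bis(benzyloxy)-2-[4-(benzyloxy)phenyl]chroman-3-ol F6.
   - DDQ in the presence of 2-ethoxyethanol would oxidise C4 to (2R,3R)-7,8-bis(benzyloxy)-2-[4-(benzyloxy)phenyl]-4-(2-ethoxyethoxy)chroman-3-ol (3,4-trans) F7.
   - Quenching aryllithium 16 with methanol would give the arene (2R)-2,3-trans-3,4-trans-7,8-bis(benzyloxy)-2-[4-(benzyloxy)phenyl]-3,4-bis(tert-butyldimethylsilyloxy)chromane F8.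
   - TMSOTf at −78 °C with excess F8 should ionise F7 at C4 and arylate it with C6 of F8, trans to the 3-hydroxyl, to rejoin the route at 22.

2. Step 12. The aryl transfer may fail through competing attack of the aryl-metal on the benzyl ester or through deprotonation at C2 with loss of configuration. The fallback is a Nozaki–Hiyama–Kishi arylation, which is non-basic and aldehyde-selective. It sets out from 10 and returns at 18. Copper-catalysed halogen exchange (CuI, N,N'-dimethylethylenediamine, NaI, dioxane, 110 °C) would give the aryl iodide (2R)-2,3-trans-3,4-trans-7,8-bis(benzyloxy)-2-[4-(benzyloxy)phenyl]-3,4-bis(tert-butyldimethylsilyloxy)-6-iodochromane F9, which would be coupled with 15 by CrCl2 and catalytic NiCl2 in DMF at rt.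

3. Step 13. The substitution may fail through acid-induced ionisation of the benzylic silyl ether of the lower unit, or through kinetic O-attack of the sulfinate followed by decomposition of the sulfinate ester. The fallback is a neutral two-step route that sets out from 18 and returns at 19. Mitsunobu thioetherification with pyridine-2-thiol (PPh3, DIAD, THF) would give the sulfide benzyl (2R)-2-{2,3-bis(benzyloxy)-6-[(Ar-D)(pyridin-2-ylsulfanyl)methyl]phenoxy}-2-[4-(benzyloxy)phenyl]acetate F10, and oxidation with H2O2 and catalytic (NH4)6Mo7O24 in EtOH would give sulfone 19.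

Further compounds
F1 | step 15 | benzyl (R)-2-[2,3-bis(benzyloxy)-6-(hydroxymethyl)phenoxy]-2-[4-(benzyloxy)phenyl]acetate | O=C(OCc1ccccc1)[C@H](Oc1c(CO)ccc(OCc2ccccc2)c1OCc1ccccc1)c1ccc(OCc2ccccc2)cc1
F2 | step 15 | benzyl (R)-2-[2,3-bis(benzyloxy)-6-(bromomethyl)phenoxy]-2-[4-(benzyloxy)phenyl]acetate | O=C(OCc1ccccc1)[C@H](Oc1c(CBr)ccc(OCc2ccccc2)c1OCc1ccccc1)c1ccc(OCc2ccccc2)cc1
F3 | step 15 | (R)-2-[2,3-bis(benzyloxy)-6-(bromomethyl)phenoxy]-2-[4-(benzyloxy)phenyl]acetaldehyde | O=C[C@H](Oc1c(CBr)ccc(OCc2ccccc2)c1OCc1ccccc1)c1ccc(OCc2ccccc2)cc1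
F4 | step 15 | (2R)-7,8-bis(benzyloxy)-2-[4-(benzyloxy)phenyl]chroman-3-ol, C3 epimers | c1ccccc1COc1ccc([C@H]2Oc3c(ccc(OCc4ccccc4)c3OCc3ccccc3)CC2O)cc1
F5 | step 15 | (R)-7,8-bis(benzyloxy)-2-[4-(benzyloxy)phenyl]chroman-3-one | c1ccccc1COc1ccc([C@H]2Oc3c(ccc(OCc4ccccc4)c3OCc3ccccc3)CC2=O)cc1
F6 | step 15 | (2R,3R)-7,8-bis(benzyloxy)-2-[4-(benzyloxy)phenyl]chroman-3-ol (2,3-cis) | c1ccccc1COc1ccc([C@H]2Oc3c(ccc(OCc4ccccc4)c3OCc3ccccc3)C[C@H]2O)cc1
F7 | step 15 | (2R,3R)-7,8-bis(benzyloxy)-2-[4-(benzyloxy)phenyl]-4-(2-ethoxyethoxy)chroman-3-ol (3,4-trans) | c1ccccc1COc1ccc([C@H]2Oc3c(ccc(OCc4ccccc4)c3OCc3ccccc3)[C@H](OCCOCC)[C@H]2O)cc1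
F8 | step 15 | (2R)-2,3-trans-3,4-trans-7,8-bis(benzyloxy)-2-[4-(benzyloxy)phenyl]-3,4-bis(tert-butyldimethylsilyloxy)chromane | c1cc2c(c(OCc3ccccc3)c1OCc1ccccc1)O[C@H](c1ccc(OCc3ccccc3)cc1)[C@@H](O[Si](C)(C)C(C)(C)C)[C@@H]2O[Si](C)(C)C(C)(C)C
F9 | step 12 | (2R)-2,3-trans-3,4-trans-7,8-bis(benzyloxy)-2-[4-(benzyloxy)phenyl]-3,4-bis(tert-butyldimethylsilyloxy)-6-iodochromane | Ic1cc2c(c(OCc3ccccc3)c1OCc1ccccc1)O[C@H](c1ccc(OCc3ccccc3)cc1)[C@@H](O[Si](C)(C)C(C)(C)C)[C@@H]2O[Si](C)(C)C(C)(C)C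
F10 | step 13 | benzyl (2R)-2-{2,3-bis(benzyloxy)-6-[(Ar-D)(pyridin-2-ylsulfanyl)methyl]phenoxy}-2-[4-(benzyloxy)phenyl]acetate, both epimers | O=C(OCc1ccccc1)[C@H](Oc1c(C(c2cc3c(c(OCc4ccccc4)c2OCc2ccccc2)O[C@H](c2ccc(OCc4ccccc4)cc2)[C@@H](O[Si](C)(C)C(C)(C)C)[C@@H]3O[Si](C)(C)C(C)(C)C)Sc2ccccn2)ccc(OCc2ccccc2)c1OCc1ccccc1)c1ccc(OCc2ccccc2)cc1
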